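**Plan**

1. Cuts: first the bond from the stereogenic linker carbon C3 to C6 of chromene ring B, giving the ring A (E)-1-aryl-buta-1,3-diene 12 and the ring B boronic acid 15. Then C1=C2 of the diene (olefination of aldehyde 8) and the C6–CHO and C6–B bonds, back to one bromide 5. Last the pyran ring of 5 (O1–C2 and C4–C4a), back to phenol 1 and enal 2.
2. Enabling feature: C3 carries CH3, the aryl C6 of ring B and the C1=C2 bond conjugated to ring A. C1–C2–C3 is therefore a 1-aryl-3-methylallyl unit, the hydrogen adduct at C4 of a 1-aryl-buta-1,3-diene. A nickel hydride puts H on C4 and the resulting η3-allyl is arylated at C3.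
3. Forward order: the pyran ring is closed first (step 1), bromide 5 is branched into the diene (steps 2 and 3) and the boronic acid (step 4), and the chain is joined to ring B last (step 5).
4. Stereochemistry: the only stereocentre (C3, S) is created in step 5 under control of the chiral ligand on nickel. The E alkene is set in the olefination and kept by the syn,syn-allyl.

Key step: step 5

Remark on the chemistry: ring A is the chromene on the alkene carbon C1, ring B the chromene on the stereocentre C3, and C4 is the methyl carbon. The stereocentre is S (ring B aryl > alkenyl > CH3 > H). Compounds 1, 2 and 9 are taken to be commercial. PhB(OH)2 in step 1 acts as a template and is released unchanged on aqueous work-up. The ligand in step 5 is a 7-amino-7'-[bis(3,5-di-tert-butylphenyl)phosphanyl]-1,1'-spirobiindane; the antipode that gives the S product is to be assigned in a trial on the diphenyl model and used throughout.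

**Route**

Step 1
Reactants: 1 4-bromo-3-methoxyphenol; 2 3-methylbut-2-enal
Product: 5 6-bromo-7-methoxy-2,2-dimethyl-2H-chromene, via dioxaborin 3 (not isolated), via o-quinone methide 4 (not isolated)
Conditions: PhB(OH)2 (1 equiv), propionic acid (cat.), toluene, reflux, Dean–Stark
Reagents that add atoms: none
Why: Phenylboronic acid templates the ortho-hydroxyalkylation of phenol 1 by the enal to dioxaborin 3, which on heating loses the boron unit to give o-quinone methide 4 that closes by oxa-6π electrocyclization (boronic acid-mediated 2H-chromene synthesis), and the ortho carbon para to OMe should react because the other ortho carbon lies between OH and an OMe group that bromine forces to turn towards it.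

Step 2
Reactants: 5 6-bromo-7-methoxy-2,2-dimethyl-2H-chromene
Product: 8 7-methoxy-2,2-dimethyl-2H-chromene-6-carbaldehyde, via aryllithium 6 (not isolated), via lithium hemiaminalate 7 (not isolated)
Conditions: n-BuLi, THF, −78 °C; DMF, −78 to 0 °C; H2O
Reagents that add atoms: N,N-dimethylformamide (DMF), CN(C)C=O
Why: Bromine–lithium exchange at −78 °C is much faster than addition of n-BuLi to the chromene alkene, and aryllithium 6 is formylated by DMF (Bouveault formylation) through hemiaminalate 7, which collapses to the aldehyde on aqueous quench.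

Step 3
Reactants: 8 7-methoxy-2,2-dimethyl-2H-chromene-6-carbaldehyde; 9 diethyl allylphosphonate
Product: 12 (E)-6-(buta-1,3-dien-1-yl)-7-methoxy-2,2-dimethyl-2H-chromene, via lithiated allylphosphonate 10 (not isolated), via oxidophosphonate adduct 11 (not isolated)
Conditions: 9, n-BuLi, THF, −78 °C; then 8; HMPA, −78 °C to rt
Reagents that add atoms: none
Why: Horner–Wadsworth–Emmons olefination of 8 by the α-lithiated allylphosphonate 10, in which HMPA promotes reversible addition and loss of diethyl phosphate from adduct 11 so that the (E)-configured terminal diene is expected to predominate.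

Step 4
Reactants: 5 6-bromo-7-methoxy-2,2-dimethyl-2H-chromene
Product: 15 (7-methoxy-2,2-dimethyl-2H-chromen-6-yl)boronic acid, via arylmagnesium bromide 13 (not isolated), via bromomagnesium triisopropoxyborate 14 (not isolated)
Conditions: Mg turnings (I2 cat.), THF, reflux; B(OiPr)3, −78 °C to rt; 1 M HCl to pH 5, 0 °C
Reagents that add atoms: triisopropyl borate, CC(C)OB(OC(C)C)OC(C)C; water, O
Why: Magnesium inserts into the aryl C–Br bond to give Grignard reagent 13, to which the chromene alkene and the ethers are inert; the hindered borate traps it at low temperature as the mono-aryl ate complex 14, and hydrolysis at about pH 5 gives the boronic acid (Grignard borylation) under conditions mild enough for the acid-sensitive chromene.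

Step 5
Reactants: 12 (E)-6-(buta-1,3-dien-1-yl)-7-methoxy-2,2-dimethyl-2H-chromene; 15 (7-methoxy-2,2-dimethyl-2H-chromen-6-yl)boronic acid
Product: 16 7-methoxy-6-[(1E,3S)-3-(7-methoxy-2,2-dimethyl-2H-chromen-6-yl)but-1-en-1-yl]-2,2-dimethyl-2H-chromene
Conditions: Ni(cod)2 (5 mol %), chiral spiro aminophosphine ligand (6 mol %), 15 (1.5 equiv), MeOH/THF, 30 °C, argon
Reagents that add atoms: none
Why: Zerovalent nickel on the chiral aminophosphine is converted by methanol into a nickel hydride that delivers H to the terminal CH2 (C4) of diene 12, giving a 1-aryl-3-methyl-η3-allyl nickel; transmetalation from 15 (as its methoxyborate) and C–C reductive elimination at the methyl-bearing terminus C3 release 16 and return zerovalent nickel. The closest known reaction type is the nickel-catalysed enantioselective 1,2-hydroarylation of 1-aryl-1,3-dienes and styrenes by arylboronic acids in an alcohol. No ring is closed in this step. The one new stereocentre (C3, S) is controlled by the chiral ligand alone, which fixes the allyl face to which the aryl group is delivered, since π–σ–π interconversion of the allyl is expected to be faster than coupling. The step needs arylation at C3 and not at C1, secured by retention of the C1=C2 conjugation with electron-rich ring A and by the ortho OMe group shielding C1, and it needs E geometry, secured by the syn,syn-allyl. It also needs hydride addition to the diene only, secured because the chromene C3=C4 bonds are cis-disubstituted and flanked by the quaternary C2, so that they should bind and insert far more slowly than a terminal diene.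

**Compound list**

1 | 4-bromo-3-methoxyphenol | COc1cc(O)ccc1Br | starting material
2 | 3-methylbut-2-enal | CC(C)=CC=O | starting material
3 | 6-bromo-7-methoxy-4-(2-methylprop-1-en-1-yl)-2-phenyl-4H-1,3,2-benzodioxaborinine (racemic) | CC(C)=CC1OB(c2ccccc2)Oc2cc(OC)c(Br)cc21 | intermediate
4 | 4-bromo-3-methoxy-6-(3-methylbut-2-en-1-ylidene)cyclohexa-2,4-dien-1-one | CC(C)=CC=C1C=C(Br)C(OC)=CC1=O | intermediate
5 | 6-bromo-7-methoxy-2,2-dimethyl-2H-chromene | COc1cc2OC(C)(C)C=Cc2cc1Br | intermediate
6 | (7-methoxy-2,2-dimethyl-2H-chromen-6-yl)lithium | COc1cc2OC(C)(C)C=Cc2cc1[Li] | intermediate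
7 | lithium (dimethylamino)(7-methoxy-2,2-dimethyl-2H-chromen-6-yl)methanolate | COc1cc2OC(C)(C)C=Cc2cc1C(O[Li])N(C)C | intermediate
8 | 7-methoxy-2,2-dimethyl-2H-chromene-6-carbaldehyde | COc1cc2OC(C)(C)C=Cc2cc1C=O | intermediate
9 | diethyl allylphosphonate | C=CCP(=O)(OCC)OCC | starting material
10 | diethyl (1-lithioallyl)phosphonate | C=CC([Li])P(=O)(OCC)OCC | intermediate
11 | lithium 2-(diethoxyphosphoryl)-1-(7-methoxy-2,2-dimethyl-2H-chromen-6-yl)but-3-en-1-olate (diastereomer mixture) | COc1cc2OC(C)(C)C=Cc2cc1C(O[Li])C(C=C)P(=O)(OCC)OCC | intermediate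
12 | (E)-6-(buta-1,3-dien-1-yl)-7-methoxy-2,2-dimethyl-2H-chromene | COc1cc2OC(C)(C)C=Cc2cc1/C=C/C=C | intermediate
13 | (7-methoxy-2,2-dimethyl-2H-chromen-6-yl)magnesium bromide | COc1cc2OC(C)(C)C=Cc2cc1[Mg]Br | intermediate
14 | bromomagnesium triisopropoxy(7-methoxy-2,2-dimethyl-2H-chromen-6-yl)borate | Br[Mg+].COc1cc2OC(C)(C)C=Cc2cc1[B-](OC(C)C)(OC(C)C)OC(C)C | intermediate
15 | (7-methoxy-2,2-dimethyl-2H-chromen-6-yl)boronic acid | COc1cc2OC(C)(C)C=Cc2cc1B(O)O | intermediate
16 | 7-methoxy-6-[(1E,3S)-3-(7-methoxy-2,2-dimethyl-2H-chromen-6-yl)but-1-en-1-yl]-2,2-dimethyl-2H-chromene | COc1cc2c(cc1/C=C/[C@H](C)c1cc3c(cc1OC)OC(C)(C)C=C3)C=CC(C)(C)O2 | target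

**Step count**

Total steps: 5. Longest linear sequence: 4 steps (steps 1, 2, 3, 5); step 4 is the one-step branch from 5.

**Steps most likely to fail**

Step 5. The risks are erosion of enantio- and regiocontrol, because both partners carry an OMe group ortho to the reacting carbon, protodeboronation of the electron-rich boronic acid in methanol, and nickel hydride addition to a chromene alkene or isomerisation of the product alkene. The fallback sets out from aldehyde 8 and comes back to the route at 16; it sets the stereocentre by a reagent-controlled ketone reduction and transfers it. A Wittig reaction of 8 with 1-(triphenylphosphoranylidene)propan-2-one (toluene, 90 °C) should give (E)-4-(7-methoxy-2,2-dimethyl-2H-chromen-6-yl)but-3-en-2-one F1. Corey–Bakshi–Shibata reduction with (S)-Me-CBS ((S)-1-methyl-3,3-diphenyltetrahydro-1H,3H-pyrrolo[1,2-c][1,3,2]oxazaborole) and catecholborane (toluene, −78 °C) is expected to give (R,E)-4-(7-methoxy-2,2-dimethyl-2H-chromen-6-yl)but-3-en-2-ol F2. PivCl, pyridine and DMAP (CH2Cl2, 0 °C) convert it into (R,E)-4-(7-methoxy-2,2-dimethyl-2H-chromen-6-yl)but-3-en-2-yl pivalate F3. Boronic acid 15 is dehydrated by toluene azeotrope to 2,4,6-tris(7-methoxy-2,2-dimethyl-2H-chromen-6-yl)boroxine F4. Stereospecific nickel-catalysed allyl–aryl coupling of F3 with F4 (Ni(cod)2, BnPPh2, NaOMe, MeCN, rt) should then give 16, with arylation at the methyl-bearing allyl terminus. Net inversion at the carbinol carbon is expected (anti oxidative addition, inner-sphere reductive elimination), hence the R pivalate; should the coupling prove retentive, the antipodal CBS catalyst supplies the S pivalate.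

Step 3. The risks are attack through the γ-carbon of the ambident allyl anion, and incomplete or non-selective elimination leaving hydroxyphosphonate or an E/Z mixture of a diene that also oligomerises readily. The fallback sets out from 8 and comes back at 12; it builds the diene one alkene at a time. A Wittig reaction of 8 with the stabilised ylide (triphenylphosphoranylidene)acetaldehyde (toluene, 80 °C) should give (E)-3-(7-methoxy-2,2-dimethyl-2H-chromen-6-yl)prop-2-enal F5. Methylenation of F5 with Ph3P=CH2 (from Ph3PCH3Br and KOtBu, THF, 0 °C) should give 12, which is used at once.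

Step 1. The risks are sluggish ortho-hydroxyalkylation of the bromine-deactivated phenol, self-condensation of the enal, and acid-induced oligomerisation of the electron-rich chromene on long heating. The fallback sets out from 1 and comes back at 5; it replaces the condensation by O-alkylation and a sigmatropic cascade under neutral conditions. O-Alkylation of 1 with 3-chloro-3-methylbut-1-yne (DBU, CuCl2 cat., MeCN, 0 °C) should give 1-bromo-2-methoxy-4-[(2-methylbut-3-yn-2-yl)oxy]benzene F6. Heating F6 in N,N-diethylaniline (about 180 °C) should bring about propargyl Claisen rearrangement, enolisation and a 1,5-hydrogen shift to the same o-quinone methide 4, which closes to 5.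

**Further compounds**

F1 | step 5 | (E)-4-(7-methoxy-2,2-dimethyl-2H-chromen-6-yl)but-3-en-2-one | COc1cc2OC(C)(C)C=Cc2cc1/C=C/C(C)=O
F2 | step 5 | (R,E)-4-(7-methoxy-2,2-dimethyl-2H-chromen-6-yl)but-3-en-2-ol | COc1cc2OC(C)(C)C=Cc2cc1/C=C/[C@@H](C)O
F3 | step 5 | (R,E)-4-(7-methoxy-2,2-dimethyl-2H-chromen-6-yl)but-3-en-2-yl pivalate | COc1cc2OC(C)(C)C=Cc2cc1/C=C/[C@@H](C)OC(=O)C(C)(C)C
F4 | step 5 | 2,4,6-tris(7-methoxy-2,2-dimethyl-2H-chromen-6-yl)boroxine | COc1cc2OC(C)(C)C=Cc2cc1B1OB(c2cc3C=CC(C)(C)Oc3cc2OC)OB(c2cc3C=CC(C)(C)Oc3cc2OC)O1
F5 | step 3 | (E)-3-(7-methoxy-2,2-dimethyl-2H-chromen-6-yl)prop-2-enal | COc1cc2OC(C)(C)C=Cc2cc1/C=C/C=O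
F6 | step 1 | 1-bromo-2-methoxy-4-[(2-methylbut-3-yn-2-yl)oxy]benzene | COc1cc(OC(C)(C)C#C)ccc1Br
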